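**Retrosynthetic overview**

1. The route rests on ring B, the 2'-hydroxy-6'-pentylbenzoic acid ring (C1' bears CO2H, C4' the depside oxygen). Its C3'–C6' segment, with the C4' oxygen and the pentyl chain, is C3–C6 of 4-hydroxy-6-pentyl-2-pyrone, and C1'/C2' are the two carbons of a 3-siloxypropiolate.
2. Key disconnection: C6'–C1' and C3'–C2' are cut, with CO2 restored as the pyrone O1–C2 bridge. This gives a 4-aroyloxy-6-pentyl-2-pyrone and benzyl 3-(triisopropylsiloxy)propiolate.
3. The depside ester C7(=O)–O–C4' is made before ring B exists, by O-acylation of the pyrone's single hydroxyl with the ring A acid chloride, so the 2'-OH and 4'-OH never have to be told apart.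
4. Ring A (2-hydroxy-4-methoxy-6-propylbenzoyl) comes from divarinol, the pyrone from triacetic acid lactone by butylation, and the alkyne from trimethylsilylacetylene via an ynolate and benzyl chloroformate.
5. Ring order: ring A and the pyrone ring are bought as rings; ring B is formed last, from the pyrone ring, and is followed by desilylation and hydrogenolysis.

Key step: step 10

Assumption: the target is achiral and the bicyclic lactone 21 is a transient racemate, so no stereocontrol is required anywhere in the route.

**Route**

Step 1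
Reactants: 1 divarinol (5-propylbenzene-1,3-diol)
Product: 3 2,4-dihydroxy-6-propylbenzaldehyde, via aryl iminium chloride 2 (not isolated)
Conditions: POCl3, DMF, 0 °C → rt; then H2O, 50 °C
Reagents that add atoms: N,N-dimethylformamide, CN(C)C=O; water, O
Why: Vilsmeier–Haack formylation of a 5-alkylresorcinol should go at C4 (ortho to one hydroxyl, para to the other) and not at the crowded C2 between the hydroxyls; the iminium salt is hydrolysed on work-up.

Step 2
Reactants: 3 2,4-dihydroxy-6-propylbenzaldehyde
Product: 4 2-hydroxy-4-methoxy-6-propylbenzaldehyde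
Conditions: MeI (1.05 equiv), K2CO3, acetone, rt
Reagents that add atoms: iodomethane, CI
Why: Williamson etherification; the 2-hydroxyl is held in a hydrogen bond to the aldehyde, so the free and more acidic 4-hydroxyl should be methylated selectively with one equivalent of MeI.

Step 3
Reactants: 4 2-hydroxy-4-methoxy-6-propylbenzaldehyde
Product: 5 2-(benzyloxy)-4-methoxy-6-propylbenzaldehyde
Conditions: BnBr, K2CO3, DMF, 60 °C
Reagents that add atoms: benzyl bromide, BrCc1ccccc1
Why: Williamson etherification of the remaining chelated phenol under more forcing conditions; nothing else in 4 is alkylated.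

Step 4
Reactants: 5 2-(benzyloxy)-4-methoxy-6-propylbenzaldehyde
Product: 6 2-(benzyloxy)-4-methoxy-6-propylbenzoic acid
Conditions: NaClO2, NaH2PO4, 2-methyl-2-butene, t-BuOH–H2O, rt
Reagents that add atoms: sodium chlorite, [Na+].[O-]Cl=O
Why: Pinnick oxidation tolerates the hindered, electron-rich aldehyde, and the alkene scavenger removes HOCl before it can chlorinate the ring.

Step 5
Reactants: 7 triacetic acid lactone (4-hydroxy-6-methyl-2H-pyran-2-one); 8 1-iodobutane
Product: 10 4-hydroxy-6-pentyl-2H-pyran-2-one, via dilithium dianion 9 (not isolated)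
Conditions: LiN(i-Pr)2 (2.2 equiv), THF–DMPU, −78 °C; then 8, −78 → 0 °C; aq. HCl
Reagents that add atoms: none
Why: Dianion alkylation; the second deprotonation takes place at the C6 methyl group, and this vinylogous carbanion is the most nucleophilic site, so butylation there should give the pentyl chain.

Step 6
Reactants: 6 2-(benzyloxy)-4-methoxy-6-propylbenzoic acid; 10 4-hydroxy-6-pentyl-2H-pyran-2-one
Product: 12 2-oxo-6-pentyl-2H-pyran-4-yl 2-(benzyloxy)-4-methoxy-6-propylbenzoate, via aroyl chloride 11 (not isolated)
Conditions: (COCl)2, cat. DMF, CH2Cl2, 0 °C → rt, evaporate; then 10, Et3N, CH2Cl2, 0 °C → rt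
Reagents that add atoms: none
Why: Acyl substitution of the acid chloride by the acidic pyrone 4-hydroxyl; DMAP and cyanide are left out because they would promote a Fries-type shift of the aroyl group from O4 to C3.

Step 7
Reactants: 13 trimethylsilylacetylene
Product: 16 triisopropyl{[(trimethylsilyl)ethynyl]oxy}silane, via lithium silylacetylide 14 (not isolated), via lithium silylynolate 15 (not isolated)
Conditions: n-BuLi, THF, −78 °C; t-BuOOLi (from t-BuOOH, LiN(SiMe3)2), −78 → 0 °C; TIPSOTf, −78 → 0 °C
Reagents that add atoms: tert-butyl hydroperoxide, CC(C)(C)OO; triisopropylsilyl trifluoromethanesulfonate, CC(C)[Si](C(C)C)(C(C)C)OS(=O)(=O)C(F)(F)F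
Why: Julia-type oxidation of a lithium acetylide at the peroxide oxygen gives the ynolate, and the bulky silyl triflate should silylate it at oxygen, as in the standard preparation of triisopropylsilyl ynol ethers.

Step 8
Reactants: 16 triisopropyl{[(trimethylsilyl)ethynyl]oxy}silane
Product: 17 (ethynyloxy)triisopropylsilane
Conditions: K2CO3 (0.1 equiv), MeOH–THF, −20 → 0 °C, short reaction time, pentane extraction
Reagents that add atoms: none
Why: Base-catalysed protodesilylation; methoxide should attack the unhindered trimethylsilyl group on the sp carbon much faster than the oxygen-bound silicon, which is shielded by three isopropyl groups.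

Step 9
Reactants: 17 (ethynyloxy)triisopropylsilane; 18 benzyl chloroformate
Product: 20 benzyl 3-[(triisopropylsilyl)oxy]prop-2-ynoate, via lithium siloxyacetylide 19 (not isolated)
Conditions: n-BuLi, THF, −78 °C; then cannulated into 18 (1.5 equiv), THF, −78 °C; cold aq. NaHCO3, filtration through Et3N-deactivated silica, used at once
Reagents that add atoms: none
Why: Deprotonation of a terminal ynol ether and acylation of the acetylide with a chloroformate, as is done with lithium alkoxyacetylides; inverse addition at −78 °C should suppress a second addition and silyl transfer between acetylides.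

Step 10
Reactants: 12 2-oxo-6-pentyl-2H-pyran-4-yl 2-(benzyloxy)-4-methoxy-6-propylbenzoate; 20 benzyl 3-[(triisopropylsilyl)oxy]prop-2-ynoate (2–3 equiv)
Product: 22 benzyl 4-{[2-(benzyloxy)-4-methoxy-6-propylbenzoyl]oxy}-6-pentyl-2-[(triisopropylsilyl)oxy]benzoate, via bicyclic lactone 21 (not isolated)
Conditions: AgNTf2 (20 mol %), 4 Å MS, ClCH2CH2Cl, rt → 60 °C
Reagents that add atoms: none
Why: Proposed new method: the silver-bound siloxyalkyne should add across pyrone C3 and C6 in a (4+2) sense, either in concert or stepwise (pyrone C3 attacks the ketenium-like siloxy carbon, then the ester-bearing vinylsilver carbon closes onto C6), to give the 2-oxabicyclo[2.2.2]octadienone 21, which loses CO2 by retro-(4+2) to leave ring B as the arene. The closest known types are the thermal Diels–Alder/decarboxylation of 4-alkoxy-6-alkyl-2-pyrones with acetylenic esters and the AgNTf2-promoted benzannulation of alkyl- and aryl-substituted siloxyalkynes with 2-pyrones; a siloxyalkyne that also carries an ester is untested. Ring B is closed by an intermolecular (4+2) annulation that forms C6'–C1' and C3'–C2', followed by CO2 extrusion, with no elimination step that could eject the aroyloxy group; no stereocentre survives, since the two bridgehead centres of 21 vanish on aromatisation. The step needs one regiochemistry, the ester carbon next to the pentyl-bearing carbon, and matched polarisation should secure it: pyrone C3 is the nucleophilic and C6 the electrophilic terminus, while in the push-pull alkyne the siloxy carbon is electrophilic and the ester carbon nucleophilic. Chemoselectivity depends on the absence of nucleophiles (12 is a vinylogous anhydride) and on the bulky triisopropylsilyl group, which slows the 1,3-silyl shift to the silylketene.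

Step 11
Reactants: 22 benzyl 4-{[2-(benzyloxy)-4-methoxy-6-propylbenzoyl]oxy}-6-pentyl-2-[(triisopropylsilyl)oxy]benzoate
Product: 23 benzyl 4-{[2-(benzyloxy)-4-methoxy-6-propylbenzoyl]oxy}-2-hydroxy-6-pentylbenzoate
Conditions: Bu4NF, AcOH, THF, 0 °C
Reagents that add atoms: none
Why: Fluoride cleavage of an aryl silyl ether; the acetic acid buffer keeps the medium non-basic, so the hindered depside ester and the benzyl ester should not be attacked or transposed.

Step 12
Reactants: 23 benzyl 4-{[2-(benzyloxy)-4-methoxy-6-propylbenzoyl]oxy}-2-hydroxy-6-pentylbenzoate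
Product: 24 stenosporic acid
Conditions: H2 (1 atm), 10% Pd/C, EtOAc, rt
Reagents that add atoms: none
Why: Hydrogenolysis removes the benzyl ether and the benzyl ester together, and the aryl ester of the depside is inert to these conditions.

**Compound list**

1 | divarinol (5-propylbenzene-1,3-diol) | CCCc1cc(O)cc(O)c1 | starting material
2 | [(2,4-dihydroxy-6-propylphenyl)methylidene]dimethyliminium chloride | CCCc1cc(O)cc(O)c1C=[N+](C)C.[Cl-] | intermediate (not isolated)
3 | 2,4-dihydroxy-6-propylbenzaldehyde | CCCc1cc(O)cc(O)c1C=O | intermediate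
4 | 2-hydroxy-4-methoxy-6-propylbenzaldehyde | CCCc1cc(OC)cc(O)c1C=O | intermediate
5 | 2-(benzyloxy)-4-methoxy-6-propylbenzaldehyde | CCCc1cc(OC)cc(OCc2ccccc2)c1C=O | intermediate
6 | 2-(benzyloxy)-4-methoxy-6-propylbenzoic acid | CCCc1cc(OC)cc(OCc2ccccc2)c1C(=O)O | intermediate
7 | triacetic acid lactone (4-hydroxy-6-methyl-2H-pyran-2-one) | CC1=CC(O)=CC(=O)O1 | starting material
8 | 1-iodobutane | CCCCI | starting material
9 | dilithium dianion of triacetic acid lactone | [Li+].[Li+].[CH2-]C1=CC([O-])=CC(=O)O1 | intermediate (not isolated)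
10 | 4-hydroxy-6-pentyl-2H-pyran-2-one | CCCCCC1=CC(O)=CC(=O)O1 | intermediate
11 | 2-(benzyloxy)-4-methoxy-6-propylbenzoyl chloride | CCCc1cc(OC)cc(OCc2ccccc2)c1C(=O)Cl | intermediate (not isolated)
12 | 2-oxo-6-pentyl-2H-pyran-4-yl 2-(benzyloxy)-4-methoxy-6-propylbenzoate | CCCCCC1=CC(OC(=O)c2c(OCc3ccccc3)cc(OC)cc2CCC)=CC(=O)O1 | intermediate
13 | trimethylsilylacetylene | C#C[Si](C)(C)C | starting material
14 | lithium (trimethylsilyl)acetylide | [Li]C#C[Si](C)(C)C | intermediate (not isolated)
15 | lithium 2-(trimethylsilyl)ethynolate | [Li]OC#C[Si](C)(C)C | intermediate (not isolated)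
16 | triisopropyl{[(trimethylsilyl)ethynyl]oxy}silane | CC(C)[Si](OC#C[Si](C)(C)C)(C(C)C)C(C)C | intermediate
17 | (ethynyloxy)triisopropylsilane | C#CO[Si](C(C)C)(C(C)C)C(C)C | intermediate
18 | benzyl chloroformate | O=C(Cl)OCc1ccccc1 | starting material
19 | lithium [(triisopropylsilyl)oxy]acetylide | [Li]C#CO[Si](C(C)C)(C(C)C)C(C)C | intermediate (not isolated)
20 | benzyl 3-[(triisopropylsilyl)oxy]prop-2-ynoate | O=C(OCc1ccccc1)C#CO[Si](C(C)C)(C(C)C)C(C)C | intermediate
21 | benzyl 8-{[2-(benzyloxy)-4-methoxy-6-propylbenzoyl]oxy}-3-oxo-1-pentyl-5-[(triisopropylsilyl)oxy]-2-oxabicyclo[2.2.2]octa-5,7-diene-6-carboxylate (racemic) | CCCCCC12OC(=O)C(C(OC(=O)c3c(OCc4ccccc4)cc(OC)cc3CCC)=C1)C(O[Si](C(C)C)(C(C)C)C(C)C)=C2C(=O)OCc1ccccc1 | intermediate (not isolated)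
22 | benzyl 4-{[2-(benzyloxy)-4-methoxy-6-propylbenzoyl]oxy}-6-pentyl-2-[(triisopropylsilyl)oxy]benzoate | CCCCCc1cc(OC(=O)c2c(OCc3ccccc3)cc(OC)cc2CCC)cc(O[Si](C(C)C)(C(C)C)C(C)C)c1C(=O)OCc1ccccc1 | intermediate
23 | benzyl 4-{[2-(benzyloxy)-4-methoxy-6-propylbenzoyl]oxy}-2-hydroxy-6-pentylbenzoate | CCCCCc1cc(OC(=O)c2c(OCc3ccccc3)cc(OC)cc2CCC)cc(O)c1C(=O)OCc1ccccc1 | intermediate
24 | stenosporic acid | CCCCCc1cc(OC(=O)c2c(O)cc(OC)cc2CCC)cc(O)c1C(=O)O | target

**Step count and risks**

Total step count: 12. Longest linear sequence: 8 steps (steps 1, 2, 3, 4, 6, 10, 11, 12).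

Most likely to fail, step 10 (the proposed benzannulation). The ester may damp the nucleophilicity of the alkyne carbon so far that the pyrone is not engaged, and the alkyne may instead drift by a 1,3-silyl shift to the silylketene or be hydrated; transfer of the aroyl group from the vinylogous anhydride is a further risk. The fallback uses known depside chemistry and builds ring B separately. It sets out from 6 and comes back at 23. Olivetol F1 (commercial) is carboxylated with MeOMgOCO2Me in DMF at 120 °C to give olivetolic acid F2, which is esterified with BnBr and KHCO3 in DMF to give benzyl 2,4-dihydroxy-6-pentylbenzoate F3. Acid 6 is converted to acid chloride 11 as in step 6 and coupled with F3 in pyridine–CH2Cl2 at 0 °C. The 2-hydroxyl of F3 is hydrogen-bonded to the ester carbonyl, so acylation should occur at the 4-hydroxyl and give 23, which goes on to step 12.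

Second, step 8 (selective removal of the carbon-bound silyl group). An ynolate is a good leaving group, so methoxide may also strip the oxygen-bound silyl group, or methanol may add to the ynol ether. The fallback avoids silyl ynol ethers and replaces them by a purchasable alkyl ynol ether. It sets out from 18 and 12 and comes back at 24. Ethoxyethyne F4 (commercial) is lithiated with n-BuLi in THF at −78 °C to lithium ethoxyacetylide F5, which is acylated with 18 to give benzyl 3-ethoxyprop-2-ynoate F6. F6 and 12 under the conditions of step 10, kept below the temperature of ethylene loss from the ethyl ynol ether, should pass through bicyclic lactone F7 to benzyl 4-{[2-(benzyloxy)-4-methoxy-6-propylbenzoyl]oxy}-2-ethoxy-6-pentylbenzoate F8. Excess BCl3 in CH2Cl2 at −78 → 0 °C should then cleave the chelated 2'-ethyl ether, the ring A benzyl ether and the benzyl ester while sparing the unchelated 4-methoxy group, giving 24 directly.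

Third, step 6 (O-acylation of the pyrone). The hindered acyl carbon may react too slowly with the weakly nucleophilic pyronate, so that hydrolysis wins, or the aroyl group may migrate from O4 to C3. The fallback reverses the roles so that the pyrone is the electrophile and the hindered acyl carbon is never attacked. It sets out from 10 and 6 and comes back at 12. Pyrone 10 is converted with Bu4NBr and P2O5 in toluene at 100 °C into 4-bromo-6-pentyl-2H-pyran-2-one F9. Acid 6 with Cs2CO3 in DMF gives cesium 2-(benzyloxy)-4-methoxy-6-propylbenzoate F10, which should displace bromide from C4 of F9 by addition–elimination at rt to give 12.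

**Further compounds**

F1 | step 10 | olivetol (5-pentylbenzene-1,3-diol) | CCCCCc1cc(O)cc(O)c1
F2 | step 10 | olivetolic acid (2,4-dihydroxy-6-pentylbenzoic acid) | CCCCCc1cc(O)cc(O)c1C(=O)O
F3 | step 10 | benzyl 2,4-dihydroxy-6-pentylbenzoate | CCCCCc1cc(O)cc(O)c1C(=O)OCc1ccccc1
F4 | step 8 | ethoxyethyne | CCOC#C
F5 | step 8 | lithium ethoxyacetylide | [Li]C#COCC
F6 | step 8 | benzyl 3-ethoxyprop-2-ynoate | CCOC#CC(=O)OCc1ccccc1
F7 | step 8 | benzyl 8-{[2-(benzyloxy)-4-methoxy-6-propylbenzoyl]oxy}-5-ethoxy-3-oxo-1-pentyl-2-oxabicyclo[2.2.2]octa-5,7-diene-6-carboxylate (racemic) | CCCCCC12OC(=O)C(C(OC(=O)c3c(OCc4ccccc4)cc(OC)cc3CCC)=C1)C(OCC)=C2C(=O)OCc1ccccc1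
F8 | step 8 | benzyl 4-{[2-(benzyloxy)-4-methoxy-6-propylbenzoyl]oxy}-2-ethoxy-6-pentylbenzoate | CCCCCc1cc(OC(=O)c2c(OCc3ccccc3)cc(OC)cc2CCC)cc(OCC)c1C(=O)OCc1ccccc1
F9 | step 6 | 4-bromo-6-pentyl-2H-pyran-2-one | CCCCCC1=CC(Br)=CC(=O)O1
F10 | step 6 | cesium 2-(benzyloxy)-4-methoxy-6-propylbenzoate | CCCc1cc(OC)cc(OCc2ccccc2)c1C(=O)[O-].[Cs+]
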